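Abbreviations: TBS = tert-butyldimethylsilyl, PMB = 4-methoxybenzyl, Ang = angeloyl [(Z)-2-methylbut-2-enoyl], iVal = 3-methylbutanoyl, MIB = 3-exo-morpholinoisoborneol.

## The problem

Longipinane numbering is used: C1 is the ketone carbon, C2=C3 the enone alkene (methyl C12 on C3), C4 and C11 the bridgehead CH groups, C5 the cyclobutane CH next to C6 (methyls C13, C14), C7 (OH), C8 (O-iVal), C9 (OAng), and C10 the quaternary carbon with methyl C15. Target 23 is a cyclobutane (C4–C5–C11–C10) with both diagonals bridged: C4/C11 by C3=C2–C1(=O) (ring A, a bicyclo[3.1.1]heptenone) and C5/C10, on the opposite face, by C6–C9 (the seven-membered ring, a bicyclo[4.1.1]octane). The cyclobutane is "crossed" with respect to both bridges, so neither ring can exist before one of the four-membered-ring bonds is in place; a direct [2+2] would need an eleven-membered precursor. The four skeletal stereocentres C4, C5, C10 and C11 admit only one relative arrangement, so they reduce to one question of absolute sense: which bridgehead carries the carbonyl side of ring A relative to the C6 and C10 ends of the large ring. C7, C8 and C9 must be set against this skeleton (O7 and O8 cis, O9 trans to them); C9 can direct C7 and C8, but the surroundings of C9 are almost mirror-symmetric, so the skeleton cannot control C9. C6 and C10 are quaternary and flank the triol, which makes O7 and O9 neopentylic and every bond to C6 hard to form. The three oxygens carry three different groups; the angelate isomerises to the tiglate under basic, nucleophilic or hot conditions, acyl groups can migrate between O7, O8 and O9, and the enone–cyclobutane unit is sensitive to light and strong acid. The feature that opens the problem is that C5 is a CH of the cyclobutane bonded to both bridgeheads: with a carbonyl at C5, ring A plus the cyclobutane is the adduct of a ketene (C5=C4) and the trisubstituted alkene C11=C10 tethered by C1–C2–C3. In that adduct C3 appears as an exocyclic methylene, and C1, allylic to that alkene and a ketone in 23, is free to carry a temporary stereocentre.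

## Retrosynthesis

Acyl groups and the C7/C8 oxygens. The O8–acyl bond is cut (23 to diol 22), then the two C–O bonds at C7 and C8 (22 to alkene 21), then the O9–acyl bond (21 to allylic alcohol 20, from PMB ether 19). A cis-diol trans to an allylic oxygen is what osmylation of a C7=C8 alkene next to C9–O delivers. A C8=C9 alkene would give the wrong (cis) O8/O9 relation, and an epoxide route would need substitution at a neopentylic carbon. The angelate goes on while O9–H is the only hydroxyl, the isovalerate goes on the less hindered diol hydroxyl, and O7–H is left free. The forward steps must osmylate anti to O9 and faster at the isolated cis-alkene than at the two conjugated trisubstituted alkenes.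

Ring A. The enone of 19 is traced to the β,γ-unsaturated ketone 18 (C3=C12 exocyclic), to carbinol 17 and to silyl ether 16. No C–C bond is cut. The change makes C1 an sp3 carbinol, a stereocentre that costs nothing because it disappears on oxidation, and it makes C2=C3 the exocyclic alkene that vinylketene chemistry produces. Late allylic oxidation of a C1 methylene instead would leave the absolute configuration without a controller.

C5–H. Compound 16 is traced to xanthate 15 and tertiary alcohol 14 (C5–H to C5–O). The oxygen is the remnant of the C5 carbonyl that the key step needs. It is removed only after the seven-membered ring is closed, because the C5 radical can then accept hydrogen only on the face of the C1–C3 bridge, so C5 needs no control.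

Seven-membered ring. C7=C8 is cut (14 to diene 13, ring-closing metathesis) and then C5–C6 (13 to cyclobutanone 12 plus a C5 allyl-metal reagent that reacts through its substituted terminus). Closing at C7–C8 keeps the reacting carbons away from the quaternary centres and leaves the alkene where the diol is needed. C6, the hardest carbon to attach, is added to a strained, non-enolisable ketone, and the two chains sit 1,3-cis on the cyclobutane. Precursor 12 is bicyclic and carries only what the key step leaves.

Key disconnection. C5–C11 and C4–C10 are cut (12 to vinylketene 11, acid chloride 10 and acid 9). Two rings, the cyclobutane and three stereocentres (C4, C10, C11) go at once, and the precursor is an open chain with two carbinol centres and two E-alkenes. Against other [2+2] cuts, this one needs only the three-carbon tether that is the bridge itself, and its polarity (central ketene carbon to the less substituted alkene carbon) gives the bridged bicycle for this substitution pattern. The forward reaction must translate the E geometry of C10=C11 into C15 syn to the bridge, and the C1 silyloxy group must choose the alkene face.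

Acyclic precursor. C1–C2 is cut (ester 8 from 7, from enal 4 plus silyl dienol ether 6, itself from ester 5; vinylogous Mukaiyama aldol) and C8–C9 is cut (4 from 3 and alcohol 2, from acetal–aldehyde 1 plus a vinyl nucleophile). Both carbinol centres come from catalyst-controlled additions to conjugated aldehydes. The C10=C11 geometry is bought with 1, the C3=C4 geometry follows from the aldol, and the two aldehyde groups of the central unit are revealed one after the other.

## Roads not taken

Alternative 1: cut C4–C10 only and make the cyclobutane last on a cis-fused six–seven bicycle, the plan most chemists would draw first. The forward key step is displacement of the allylic C4 sulfonate by the C10 enolate of keto mesylate A1 (4-exo-tet) to give tricyclic ketone A2. The chosen plan is better for these reasons: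
- The closure must form a quaternary carbon in a four-membered ring from a hindered enolate; O-alkylation, elimination and allylic transposition compete.
- A1 needs a cis ring fusion and a correctly oriented leaving group set by separate operations on a flexible bicycle that is itself long to build.
- A2 lacks the C7 and C8 oxygens and has no handle for absolute configuration.
- The ketene route sets C4, C10 and C11 in one step from alkene geometry and one carbinol.

Alternative 2: keep ring A and the cyclobutane from the chiral pool and cut C5–C6 and C9–C10. (1R,5R)-Verbenone A3 has the enone and bridgeheads in the right absolute sense. The forward key step would be twofold C–H functionalisation of A3 (one methyl of the gem-dimethyl bridge and the cyclobutane methylene C–H on the same face), then annulation of C6–C9. The chosen plan is better because no directing group in A3 reaches both sites, a cyclobutane C–H bond is among the least reactive, and both new bonds would end at neopentylic or quaternary positions. The steps saved on the core would be spent on these two bonds.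

Alternative 3: cut C4–C10 and C5–C11 with nothing else in place, by transannular [2+2] photocycloaddition of the eleven-membered trienone A4 (drawn without the C7–C9 oxygens). This removes the most bridges, one ring to three. The chosen plan is better for these reasons:
- The needed bonding is crossed with respect to both tethers, whereas 1,5-closure (C4 to C11, a five-membered ring) would lead to the linear fused isomer.
- Excited medium-ring dienones isomerise at their alkenes, which would scramble C10 and C4/C5.
- A4 with three defined alkenes and three carbinol centres is harder to make than acid 9, and nothing controls the absolute sense.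

Key step: step 7

Assumption: 1 is bought as the E isomer; the sense of induction of the ligand in step 1 and the catalyst in step 4 is taken from their behaviour with conjugated aldehydes and is to be confirmed by MTPA ester analysis of 2 and 7 (the enantiomeric ligand or catalyst is used if the sense is opposite).
Naming: tricyclic compounds carry longipinane numbering; C4, C10 and C11 (and C5 where it bears hydrogen) are configured as in 23.

Step 1
Reactants: 1 (2E)-4,4-dimethoxy-2-methylbut-2-enal
Product: 2 (3R,4E)-6,6-dimethoxy-4-methylhexa-1,4-dien-3-ol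
Conditions: (CH2=CH)2Zn [from ZnCl2 + 2 CH2=CHMgBr, THF, salts precipitated with 1,4-dioxane], (2R)-(+)-MIB (5 mol%), toluene, −20 to 0 °C; H2O work-up
Reagents that add atoms: vinylmagnesium bromide, C=C[Mg]Br
Why: Amino-alcohol-catalysed enantioselective addition of an alkenylzinc reagent to a non-enolisable conjugated aldehyde; Re-face delivery of vinyl sets C9 (R here, 9S in 23 after the priority change) and forms the C8–C9 bond.

Step 2
Reactants: 2 (3R,4E)-6,6-dimethoxy-4-methylhexa-1,4-dien-3-ol
Product: 4 (2E,4R)-3-methyl-4-(PMB-oxy)hexa-2,5-dienal, via PMB ether acetal 3 (not isolated)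
Conditions: NaH, PMBCl, Bu4NI (cat.), THF/DMF, 0 °C to rt; then aq. HCl (1 mol/L), THF, 0 °C
Reagents that add atoms: 4-methoxybenzyl chloride, COc1ccc(CCl)cc1; water, O
Why: Williamson etherification followed by acid hydrolysis of the conjugated dimethyl acetal; the E geometry and C9 are untouched, and cold dilute acid spares the doubly allylic ether.

Step 3
Reactants: 5 methyl 3-methylbut-2-enoate
Product: 6 tert-butyl[(1-methoxy-3-methylbuta-1,3-dien-1-yl)oxy]dimethylsilane (ketene acetal geometry inconsequential)
Conditions: LiN(iPr)2, DMPU, THF, −78 °C; TBSCl, −78 °C to rt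
Reagents that add atoms: tert-butyldimethylsilyl chloride, CC(C)(C)[Si](C)(C)Cl
Why: γ-Deprotonation of the β,β-dimethyl enoate and O-silylation of the dienolate gives the vinylogous silyl ketene acetal.

Step 4
Reactants: 4 (2E,4R)-3-methyl-4-(PMB-oxy)hexa-2,5-dienal; 6 tert-butyl[(1-methoxy-3-methylbuta-1,3-dien-1-yl)oxy]dimethylsilane
Product: 7 methyl (2E,5S,6E,8R)-5-hydroxy-3,7-dimethyl-8-(PMB-oxy)deca-2,6,9-trienoate
Conditions: SiCl4 (1.1 equiv), (S,S)-bisphosphoramide catalyst (from (S)-N,N′-dimethyl-1,1′-binaphthyl-2,2′-diamine, pentane-1,5-diyl linked, 2 mol%), iPr2NEt (10 mol%), CH2Cl2, −78 °C; H2O work-up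
Reagents that add atoms: none
Why: Catalytic enantioselective vinylogous Mukaiyama aldol reaction of a conjugated aldehyde; attack through the γ-carbon on the Si face forms C1–C2 and sets C1 (S) under catalyst control (C9 is remote), and the new trisubstituted alkene is E.

Step 5
Reactants: 7 methyl (2E,5S,6E,8R)-5-hydroxy-3,7-dimethyl-8-(PMB-oxy)deca-2,6,9-trienoate
Product: 8 methyl (2E,5S,6E,8R)-3,7-dimethyl-8-(PMB-oxy)-5-(TBS-oxy)deca-2,6,9-trienoate
Conditions: TBSCl, imidazole, DMF, rt
Reagents that add atoms: tert-butyldimethylsilyl chloride, CC(C)(C)[Si](C)(C)Cl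
Why: Silylation of the secondary allylic alcohol under non-acidic conditions; the silyl ether blocks lactonisation and is the group that steers step 7.

Step 6
Reactants: 8 methyl (2E,5S,6E,8R)-3,7-dimethyl-8-(PMB-oxy)-5-(TBS-oxy)deca-2,6,9-trienoate
Product: 9 (2E,5S,6E,8R)-3,7-dimethyl-8-(PMB-oxy)-5-(TBS-oxy)deca-2,6,9-trienoic acid
Conditions: LiOH, THF/MeOH/H2O, 40 °C; then aq. HCl to pH 4, 0 °C
Reagents that add atoms: lithium hydroxide, [Li+].[OH-]
Why: Saponification of the methyl ester; silyl and PMB ethers are stable to aqueous hydroxide and the alkene geometry is retained.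

Step 7
Reactants: 9 (2E,5S,6E,8R)-3,7-dimethyl-8-(PMB-oxy)-5-(TBS-oxy)deca-2,6,9-trienoic acid
Product: 12 (1R,2S,5R,7R)-7-methyl-4-methylidene-7-[(1R)-1-(PMB-oxy)prop-2-en-1-yl]-2-(TBS-oxy)bicyclo[3.1.1]heptan-6-one, via acid chloride 10 (not isolated), via vinylketene 11 (not isolated)
Conditions: Me2C=C(Cl)NMe2, CH2Cl2, 0 °C to rt; concentrate; slow addition to Et3N (5 equiv), toluene, 110 °C, final 0.005 mol/L, dark
Reagents that add atoms: none
Why: Intramolecular vinylketene–alkene [2+2] cycloaddition. The chloroenamine gives acid chloride 10 without free HCl, and Et3N removes HCl across C4 and the C12 methyl (cis to the acyl group) to give the cross-conjugated vinylketene 11. The closest known reaction type is the thermal cyclisation of (2E)-3-methylalka-2,6-dienoyl chlorides with Et3N to 2-methylidenebicyclo[3.1.1]heptan-6-ones. The addition is concerted but asynchronous: the ketene carbon C5 bonds first to C11, the less substituted alkene carbon (six-membered ring C5–C4–C3–C2–C1–C11), charge builds at the tertiary C10, and C4–C10 closes the cyclobutanone; this polarity secures the bridged over the fused bicycle. The addition is suprafacial on the alkene, so the E geometry puts C15 cis to C1, syn to the bridge, and the C9 branch anti (C10), while the tether forces C4 and C11 cis. The alkene face is chosen by C1: with C2 turned toward the ketene, the inward C1 substituent meets the C15 methyl (allylic 1,3-strain), so hydrogen sits inside and OTBS outside, which with (S)-C1 gives the natural skeleton with OTBS anti to the C10 bridge. The terminal C8 alkene is beyond the tether, and C9 has no such strain partner and no say. Slow addition at high dilution is needed because the alkene, flanked by two allylic oxygens, is less nucleophilic than in the parent cases.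

Step 8
Reactants: 12 (1R,2S,5R,7R)-7-methyl-4-methylidene-7-[(1R)-1-(PMB-oxy)prop-2-en-1-yl]-2-(TBS-oxy)bicyclo[3.1.1]heptan-6-one
Product: 13 (1R,2S,5R,6R,7R)-7-methyl-6-(2-methylbut-3-en-2-yl)-4-methylidene-7-[(1R)-1-(PMB-oxy)prop-2-en-1-yl]-2-(TBS-oxy)bicyclo[3.1.1]heptan-6-ol
Conditions: Me2C=CHCH2MgCl, THF, −78 °C; H2O quench at −78 °C
Reagents that add atoms: 3-methylbut-2-en-1-ylmagnesium chloride, CC(C)=CC[Mg]Cl
Why: Allyl Grignard addition with allylic transposition (six-membered transition state), so the CMe2 terminus bonds to C5 and forms C5–C6; the strained cyclobutanone cannot enolise (both α-carbons are bridgeheads). Attack comes anti to the C1–C3 bridge and its OTBS group, which places C6 on the face of the C9 chain.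

Step 9
Reactants: 13 (1R,2S,5R,6R,7R)-7-methyl-6-(2-methylbut-3-en-2-yl)-4-methylidene-7-[(1R)-1-(PMB-oxy)prop-2-en-1-yl]-2-(TBS-oxy)bicyclo[3.1.1]heptan-6-ol
Product: 14 (1S,9R)-9-(PMB-oxy)-1-(TBS-oxy)longipina-3(12),7-dien-5-ol (5-OH on the face of the C1–C3 bridge)
Conditions: second-generation Hoveyda–Grubbs catalyst (5 mol%), toluene, 80 °C, 0.002 mol/L, argon sparge
Reagents that add atoms: none
Why: Ring-closing metathesis of two monosubstituted alkenes held 1,3-cis on the cyclobutane closes the seven-membered ring at C7=C8 (cis by ring size); the 1,1-disubstituted C3=C12 alkene lies on the other face and is much less reactive.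

Step 10
Reactants: 14 (1S,9R)-9-(PMB-oxy)-1-(TBS-oxy)longipina-3(12),7-dien-5-ol
Product: 15 O-[(1S,9R)-9-(PMB-oxy)-1-(TBS-oxy)longipina-3(12),7-dien-5-yl] S-methyl carbonodithioate
Conditions: KN(SiMe3)2, THF, −78 °C; CS2, −78 to 0 °C; MeI
Reagents that add atoms: carbon disulfide, S=C=S; iodomethane, CI
Why: Xanthate formation from the tertiary alkoxide; this tertiary xanthate is stable because syn elimination would need a bridgehead alkene (C4, C11) or a hydrogen on quaternary C6.

Step 11
Reactants: 15 O-[(1S,9R)-9-(PMB-oxy)-1-(TBS-oxy)longipina-3(12),7-dien-5-yl] S-methyl carbonodithioate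
Product: 16 (1S,9R)-9-(PMB-oxy)-1-(TBS-oxy)longipina-3(12),7-diene
Conditions: Bu3SnH, AIBN (cat.), toluene, 100 °C
Reagents that add atoms: none
Why: Barton–McCombie deoxygenation; the tertiary cyclobutyl radical at C5 has its lower lobe tied into the seven-membered ring, so hydrogen can only arrive on the face of the C1–C3 bridge and C5 gets the configuration of 23.

Step 12
Reactants: 16 (1S,9R)-9-(PMB-oxy)-1-(TBS-oxy)longipina-3(12),7-diene
Product: 17 (1S,9R)-9-(PMB-oxy)longipina-3(12),7-dien-1-ol
Conditions: Bu4NF, THF, 0 to 40 °C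
Reagents that add atoms: none
Why: Fluoride cleavage of the secondary silyl ether; the PMB ether and both alkenes are inert.

Step 13
Reactants: 17 (1S,9R)-9-(PMB-oxy)longipina-3(12),7-dien-1-ol
Product: 19 (9R)-9-(PMB-oxy)longipina-2,7-dien-1-one, via β,γ-enone 18 (not isolated)
Conditions: Dess–Martin periodinane, CH2Cl2, 0 °C to rt; then DBU (0.2 equiv), rt
Reagents that add atoms: none
Why: Alcohol oxidation, then base-mediated migration of the exocyclic alkene into conjugation through the C2 dienolate; C11–H is a bridgehead and cannot epimerise, and the C1 stereocentre is consumed as planned.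

Step 14
Reactants: 19 (9R)-9-(PMB-oxy)longipina-2,7-dien-1-one
Product: 20 (9R)-9-hydroxylongipina-2,7-dien-1-one
Conditions: DDQ, CH2Cl2/aq. pH 7 buffer, 0 °C
Reagents that add atoms: none
Why: Oxidative cleavage of the PMB ether by hydride abstraction at the benzylic position; the enone and the isolated alkene are not electron-rich enough to react.

Step 15
Reactants: 20 (9R)-9-hydroxylongipina-2,7-dien-1-one
Product: 21 (9R)-9-(angeloyloxy)longipina-2,7-dien-1-one
Conditions: angelic acid, 2,4,6-trichlorobenzoyl chloride, Et3N, toluene, rt; then 20, toluene, 80 °C, no DMAP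
Reagents that add atoms: angelic acid, C/C=C(/C)C(=O)O
Why: Yamaguchi-type esterification through the mixed anhydride; omitting the nucleophilic catalyst avoids addition–elimination isomerisation to the tiglate, and O9–H is the only hydroxyl present.

Step 16
Reactants: 21 (9R)-9-(angeloyloxy)longipina-2,7-dien-1-one
Product: 22 (7S,8S,9S)-9-(angeloyloxy)-7,8-dihydroxylongipin-2-en-1-one
Conditions: OsO4 (5 mol%), N-methylmorpholine N-oxide, acetone/H2O, 0 °C to rt
Reagents that add atoms: OsO4, O=[Os](=O)(=O)=O; N-methylmorpholine N-oxide, C[N+]1([O-])CCOCC1; water, O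
Why: Upjohn dihydroxylation; the isolated cis-alkene reacts faster than the two conjugated trisubstituted alkenes. OsO4 adds anti to the allylic C9–O bond, which sets C7 and C8 with both hydroxyls cis to each other and trans to O9.

Step 17
Reactants: 22 (7S,8S,9S)-9-(angeloyloxy)-7,8-dihydroxylongipin-2-en-1-one
Product: 23 (4R,5S,7S,8S,9S,10R,11R)-9-(angeloyloxy)-7-hydroxy-8-(3-methylbutanoyloxy)longipin-2-en-1-one
Conditions: (iPrCH2CO)2O (1.1 equiv), DMAP (cat.), pyridine, CH2Cl2, −20 to 0 °C
Reagents that add atoms: 3-methylbutanoic anhydride, CC(C)CC(=O)OC(=O)CC(C)C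
Why: Selective acylation of the less hindered O8–H; O7–H is neopentylic next to the gem-dimethyl carbon C6 and is expected to stay free at low temperature with one equivalent of anhydride.

Compound list

1 | (2E)-4,4-dimethoxy-2-methylbut-2-enal | O=C/C(C)=C/C(OC)OC | starting material
2 | (3R,4E)-6,6-dimethoxy-4-methylhexa-1,4-dien-3-ol | COC(OC)/C=C(\C)[C@H](O)C=C | intermediate
3 | (3R,4E)-6,6-dimethoxy-4-methyl-3-(PMB-oxy)hexa-1,4-diene | COC(OC)/C=C(\C)[C@H](OCc1ccc(OC)cc1)C=C | intermediate (not isolated)
4 | (2E,4R)-3-methyl-4-(PMB-oxy)hexa-2,5-dienal | O=C/C=C(\C)[C@H](OCc1ccc(OC)cc1)C=C | intermediate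
5 | methyl 3-methylbut-2-enoate | COC(=O)C=C(C)C | starting material
6 | tert-butyl[(1-methoxy-3-methylbuta-1,3-dien-1-yl)oxy]dimethylsilane (drawn 1Z) | CO/C(O[Si](C)(C)C(C)(C)C)=C/C(C)=C | intermediate
7 | methyl (2E,5S,6E,8R)-5-hydroxy-3,7-dimethyl-8-(PMB-oxy)deca-2,6,9-trienoate | COC(=O)/C=C(\C)C[C@H](O)/C=C(\C)[C@H](OCc1ccc(OC)cc1)C=C | intermediate
8 | methyl (2E,5S,6E,8R)-3,7-dimethyl-8-(PMB-oxy)-5-(TBS-oxy)deca-2,6,9-trienoate | COC(=O)/C=C(\C)C[C@H](O[Si](C)(C)C(C)(C)C)/C=C(\C)[C@H](OCc1ccc(OC)cc1)C=C | intermediate
9 | (2E,5S,6E,8R)-3,7-dimethyl-8-(PMB-oxy)-5-(TBS-oxy)deca-2,6,9-trienoic acid | OC(=O)/C=C(\C)C[C@H](O[Si](C)(C)C(C)(C)C)/C=C(\C)[C@H](OCc1ccc(OC)cc1)C=C | intermediate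
10 | (2E,5S,6E,8R)-3,7-dimethyl-8-(PMB-oxy)-5-(TBS-oxy)deca-2,6,9-trienoyl chloride | ClC(=O)/C=C(\C)C[C@H](O[Si](C)(C)C(C)(C)C)/C=C(\C)[C@H](OCc1ccc(OC)cc1)C=C | intermediate (not isolated)
11 | (5S,6E,8R)-7-methyl-3-methylidene-8-(PMB-oxy)-5-(TBS-oxy)deca-1,6,9-trien-1-one (vinylketene) | O=C=CC(=C)C[C@H](O[Si](C)(C)C(C)(C)C)/C=C(\C)[C@H](OCc1ccc(OC)cc1)C=C | intermediate (not isolated)
12 | (1R,2S,5R,7R)-7-methyl-4-methylidene-7-[(1R)-1-(PMB-oxy)prop-2-en-1-yl]-2-(TBS-oxy)bicyclo[3.1.1]heptan-6-one | COc1ccc(CO[C@H](C=C)[C@@]2(C)[C@@H]3[C@@H](O[Si](C)(C)C(C)(C)C)CC(=C)[C@H]2C3=O)cc1 | intermediate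
13 | (1R,2S,5R,6R,7R)-7-methyl-6-(2-methylbut-3-en-2-yl)-4-methylidene-7-[(1R)-1-(PMB-oxy)prop-2-en-1-yl]-2-(TBS-oxy)bicyclo[3.1.1]heptan-6-ol | COc1ccc(CO[C@H](C=C)[C@@]2(C)[C@@H]3[C@@H](O[Si](C)(C)C(C)(C)C)CC(=C)[C@H]2[C@]3(O)C(C)(C)C=C)cc1 | intermediate
14 | (1S,9R)-9-(PMB-oxy)-1-(TBS-oxy)longipina-3(12),7-dien-5-ol | COc1ccc(CO[C@@H]2C=CC(C)(C)[C@]3(O)[C@H]4[C@@H](O[Si](C)(C)C(C)(C)C)CC(=C)[C@@H]3[C@@]24C)cc1 | intermediate
15 | O-[(1S,9R)-9-(PMB-oxy)-1-(TBS-oxy)longipina-3(12),7-dien-5-yl] S-methyl carbonodithioate | COc1ccc(CO[C@@H]2C=CC(C)(C)[C@]3(OC(=S)SC)[C@H]4[C@@H](O[Si](C)(C)C(C)(C)C)CC(=C)[C@@H]3[C@@]24C)cc1 | intermediate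
16 | (1S,9R)-9-(PMB-oxy)-1-(TBS-oxy)longipina-3(12),7-diene | COc1ccc(CO[C@@H]2C=CC(C)(C)[C@@H]3[C@H]4[C@@H](O[Si](C)(C)C(C)(C)C)CC(=C)[C@@H]3[C@@]24C)cc1 | intermediate
17 | (1S,9R)-9-(PMB-oxy)longipina-3(12),7-dien-1-ol | COc1ccc(CO[C@@H]2C=CC(C)(C)[C@@H]3[C@H]4[C@@H](O)CC(=C)[C@@H]3[C@@]24C)cc1 | intermediate
18 | (9R)-9-(PMB-oxy)longipina-3(12),7-dien-1-one | COc1ccc(CO[C@@H]2C=CC(C)(C)[C@@H]3[C@H]4C(=O)CC(=C)[C@@H]3[C@@]24C)cc1 | intermediate (not isolated)
19 | (9R)-9-(PMB-oxy)longipina-2,7-dien-1-one | COc1ccc(CO[C@@H]2C=CC(C)(C)[C@@H]3[C@H]4C(=O)C=C(C)[C@@H]3[C@@]24C)cc1 | intermediate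
20 | (9R)-9-hydroxylongipina-2,7-dien-1-one | O[C@@H]1C=CC(C)(C)[C@@H]2[C@H]3C(=O)C=C(C)[C@@H]2[C@@]13C | intermediate
21 | (9R)-9-(angeloyloxy)longipina-2,7-dien-1-one | C/C=C(/C)C(=O)O[C@@H]1C=CC(C)(C)[C@@H]2[C@H]3C(=O)C=C(C)[C@@H]2[C@@]13C | intermediate
22 | (7S,8S,9S)-9-(angeloyloxy)-7,8-dihydroxylongipin-2-en-1-one | C/C=C(/C)C(=O)O[C@@H]1[C@@H](O)[C@@H](O)C(C)(C)[C@@H]2[C@H]3C(=O)C=C(C)[C@@H]2[C@@]13C | intermediate
23 | (4R,5S,7S,8S,9S,10R,11R)-9-(angeloyloxy)-7-hydroxy-8-(3-methylbutanoyloxy)longipin-2-en-1-one | C/C=C(/C)C(=O)O[C@@H]1[C@@H](OC(=O)CC(C)C)[C@@H](O)C(C)(C)[C@@H]2[C@H]3C(=O)C=C(C)[C@@H]2[C@@]13C | target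

Total step count: 17. Longest linear sequence: 16 steps (steps 1, 2 and 4 to 17; step 3 prepares 6).

Steps least certain to work

Step 7 (key step). The alkene carries two allylic C–O bonds and a branched C9, so cycloaddition may be slower than oligomerisation of the vinylketene or than dehydrochlorination toward C2, which gives a linear dienylketene that cannot cyclise. Facial control may also be incomplete because it rests on a single allylic interaction. Fallback: from ester 8, kinetic deconjugation (LiN(iPr)2, DMPU, THF, −78 °C; AcOH quench) gives methyl (5S,6E,8R)-7-methyl-3-methylidene-8-(PMB-oxy)-5-(TBS-oxy)deca-6,9-dienoate F1. Saponification gives the corresponding acid F2 and the chloroenamine gives its acid chloride F3. Simple α-dehydrochlorination of F3 (Et3N, 25 to 60 °C) forms the same ketene 11 without the regiochemical question, and at this temperature promotion of the cycloaddition by EtAlCl2 at −78 °C becomes an option. The route is rejoined at 12.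

Step 8. The carbonyl face anti to the bridge is flanked by the C9 branch (1,3-cis on the cyclobutane), so addition may be slow and reversible, and the adduct could equilibrate to the isomer bonded through the unsubstituted allyl terminus. Fallback: from 12, the slimmer allenylzinc reagent from 3-chloro-3-methylbut-1-yne (Mg, then ZnBr2) adds irreversibly through its substituted terminus to give the 6-(2-methylbut-3-yn-2-yl) analogue of 13, alkynyl carbinol F4. Semi-hydrogenation (H2, Pd/CaCO3 poisoned with Pb(OAc)2, quinoline) then gives 13.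

Step 10. The tertiary alkoxide sits between C6, the bridge and the OTBS group and may fail to capture CS2, or the alkoxide may fragment on warming. Fallback: from 14, oxalyl chloride without base gives the chlorooxalate F5, and sodium 2-thioxopyridin-1(2H)-olate gives the mixed oxalate F6. Heating or visible-light irradiation of F6 with tert-butyl thiol (radical chain with loss of two CO2) gives 16 directly, bypassing 15 and step 11.

Step 15. The angeloyl group may isomerise to tigloyl during activation, and the neopentylic allylic alcohol may acylate sluggishly. Fallback: from 20, coupling with 2-[bis(2,2,2-trifluoroethoxy)phosphoryl]propanoic acid (N,N′-dicyclohexylcarbodiimide, DMAP) gives phosphonate ester F7. Still–Gennari olefination of F7 with acetaldehyde (KN(SiMe3)2, 18-crown-6, THF, −78 °C) builds the Z-alkene on the substrate and gives 21.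

Step 16. Osmylation of the angelate or enone alkene may compete, and the acyloxy group may give weak facial induction at a hindered alkene. Fallback: from PMB ether 19, which has a stronger anti-directing ether and no angelate, OsO4/N-methylmorpholine N-oxide gives (7S,8S,9S)-7,8-dihydroxy-9-(PMB-oxy)longipin-2-en-1-one F8. Selective acylation at O8 with 3-methylbutanoic anhydride gives the 8-isovalerate F9, DDQ gives the 7,9-diol 8-isovalerate F10, and mixed-anhydride angeloylation of the less hindered O9–H gives 23.

Further compounds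

F1 | step 7 | methyl (5S,6E,8R)-7-methyl-3-methylidene-8-(PMB-oxy)-5-(TBS-oxy)deca-6,9-dienoate | COC(=O)CC(=C)C[C@H](O[Si](C)(C)C(C)(C)C)/C=C(\C)[C@H](OCc1ccc(OC)cc1)C=C
F2 | step 7 | (5S,6E,8R)-7-methyl-3-methylidene-8-(PMB-oxy)-5-(TBS-oxy)deca-6,9-dienoic acid | OC(=O)CC(=C)C[C@H](O[Si](C)(C)C(C)(C)C)/C=C(\C)[C@H](OCc1ccc(OC)cc1)C=C
F3 | step 7 | (5S,6E,8R)-7-methyl-3-methylidene-8-(PMB-oxy)-5-(TBS-oxy)deca-6,9-dienoyl chloride | ClC(=O)CC(=C)C[C@H](O[Si](C)(C)C(C)(C)C)/C=C(\C)[C@H](OCc1ccc(OC)cc1)C=C
F4 | step 8 | (1R,2S,5R,6R,7R)-7-methyl-6-(2-methylbut-3-yn-2-yl)-4-methylidene-7-[(1R)-1-(PMB-oxy)prop-2-en-1-yl]-2-(TBS-oxy)bicyclo[3.1.1]heptan-6-ol | COc1ccc(CO[C@H](C=C)[C@@]2(C)[C@@H]3[C@@H](O[Si](C)(C)C(C)(C)C)CC(=C)[C@H]2[C@]3(O)C(C)(C)C#C)cc1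
F5 | step 10 | (1S,9R)-9-(PMB-oxy)-1-(TBS-oxy)longipina-3(12),7-dien-5-yl chlorooxoacetate | COc1ccc(CO[C@@H]2C=CC(C)(C)[C@]3(OC(=O)C(=O)Cl)[C@H]4[C@@H](O[Si](C)(C)C(C)(C)C)CC(=C)[C@@H]3[C@@]24C)cc1
F6 | step 10 | (1S,9R)-9-(PMB-oxy)-1-(TBS-oxy)longipina-3(12),7-dien-5-yl 2-thioxopyridin-1(2H)-yl oxalate | COc1ccc(CO[C@@H]2C=CC(C)(C)[C@]3(OC(=O)C(=O)On5ccccc5=S)[C@H]4[C@@H](O[Si](C)(C)C(C)(C)C)CC(=C)[C@@H]3[C@@]24C)cc1
F7 | step 15 | (9R)-1-oxolongipina-2,7-dien-9-yl 2-[bis(2,2,2-trifluoroethoxy)phosphoryl]propanoate (mixture at the phosphonate α-carbon) | CC(C(=O)O[C@@H]1C=CC(C)(C)[C@@H]2[C@H]3C(=O)C=C(C)[C@@H]2[C@@]13C)P(=O)(OCC(F)(F)F)OCC(F)(F)F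
F8 | step 16 | (7S,8S,9S)-7,8-dihydroxy-9-(PMB-oxy)longipin-2-en-1-one | COc1ccc(CO[C@@H]2[C@@H](O)[C@@H](O)C(C)(C)[C@@H]3[C@H]4C(=O)C=C(C)[C@@H]3[C@@]24C)cc1
F9 | step 16 | (7S,8S,9S)-7-hydroxy-8-(3-methylbutanoyloxy)-9-(PMB-oxy)longipin-2-en-1-one | COc1ccc(CO[C@@H]2[C@@H](OC(=O)CC(C)C)[C@@H](O)C(C)(C)[C@@H]3[C@H]4C(=O)C=C(C)[C@@H]3[C@@]24C)cc1
F10 | step 16 | (7S,8S,9S)-7,9-dihydroxy-8-(3-methylbutanoyloxy)longipin-2-en-1-one | O[C@@H]1[C@@H](OC(=O)CC(C)C)[C@@H](O)C(C)(C)[C@@H]2[C@H]3C(=O)C=C(C)[C@@H]2[C@@]13C
A1 | alternative 1 | cis-fused keto mesylate: 4-(methanesulfonyloxy)-3,6,6,10-tetramethylbicyclo[5.4.0]undec-2-en-9-one (longipinane locants, C10 epimers) | O=C1CCC(C)(C)[C@H]2[C@H](OS(C)(=O)=O)C(C)=CC[C@H]2C1C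
A2 | alternative 1 | longipin-2-en-9-one | O=C1CCC(C)(C)[C@@H]2[C@H]3CC=C(C)[C@@H]2[C@@]13C
A3 | alternative 2 | (1R,5R)-verbenone | CC1=CC(=O)[C@@H]2C[C@H]1C2(C)C
A4 | alternative 3 | (2Z,4E,10E)-3,6,6,10-tetramethylcycloundeca-2,4,10-trien-1-one | O=C1/C=C(C)\C=C\C(C)(C)CCC/C(C)=C/1
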